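Follow the ash flask in time. D and X join to links Q, with J as by-product.

common to all: X 1.05 equiv

| flask | D | remark | time |
|---|---|---|---|
| ash | 0.40 M | the very flask that is asked about, followed so far |  |
| alder | 0.80 M | run made earlier |  |
| flask | 0.40 M |  | 30 h |

| run | time / h | Q / % | D / % |
|---|---|---|---|
| ash | 2.00 | 36.0 | 44.1 |
| ash | 4.00 | 36.6 | 38.8 |
| ash | 10.0 | 25.3 | 39.8 |
| ash | 25.0 | 14.3 | 42.2 |
| alder | 1.33 | 42.4 | 43.5 |
| alder | 4.00 | 37.2 | 37.7 |
| alder | 6.00 | 33.1 | 37.9 |
| alder | 10.0 | 26.9 | 37.4 |

(each reading ± 1 percentage point)

- ochre: at 30 h take out 90% of the J then present, then wait 10 h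
- grey: at 30 h add X, 100% of the amount charged, then wait 10 h
- teal: change nothing and wait 10 h more
- green: at 30 h add D, 50.0% of the amount charged, then wait 10 h

- the volume of additions can be left aside
- the analysis behind the earlier runs scatters by 1 percentage point, standard deviation
- steps that have been proposed: X -> G; Q <-> L; D <-> E; D + X <-> Q + J

- Q, in percent of the D first charged, at 30 h
- the remedy with the largest gain of Q, or "none" below 2 percentage points (ochre / grey / teal / green / none)
- Q present, in percent of the D first charged, after teal
- Q present, in percent of the D first charged, after green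

Read Q in the ash run. It falls from 25.3% at 10.0 h to 14.3% at 25.0 h. That gives λ = 0.0380 /h. Call λ the tail constant, the apparent first-order rate constant of the last measured stretch of Q's fall. The stretch before it reads 0.0615 /h, which is faster than λ, so in the ash run the fall is slowing.

Now bracket Q at 30 h. For the bound from above, take the last reading, 14.3%, since Q reads lower there than at 10.0 h and is assumed to keep falling. For the bound from below, assume the fall slows no further and hold λ constant to 30 h, which gives 11.8%. Both bounds carry the scatter of 1 percentage point. My own estimate is the middle, 13.1%.

The forecast gives 12.2%, inside the bracket. It gives 9.3% after teal and 12.5% after green, and it chooses grey: “Adding X converts much of the remaining D”.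

The ash flask gives 12.7%, also inside the bracket. Teal gives 10.8% and green 12.3%. The best remedy is grey, with a gain of 12 points.

    X → G (k = 0.0819 /h)
    Q ⇌ L (K = 2.10, k = 0.0787 /h)
    D ⇌ E (K = 0.380, k = 0.204 /h)
    D + X ⇌ Q + J (K = 1.30, k = 1.16 /M/h)

Use λ again on teal: the lower bound at constant λ is 8.66%, the upper bound 12.7%, and the flask's 10.8% lies between. Left to 5.0 d, the same flask holds Q at 6.59%, a mean constant of 0.00725 /h since 30 h, far slower than λ. Yet the flask has not come to rest at 30 h. Ten times that time lowers Q by 9 points to 3.64%, raises D by 21 points to 63.9%, and leaves X, the limiting reagent, at 0.394% of its charge.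

The runs were generated by integration from invented constants, noise included.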